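**Strategy.** Everything rests on disconnecting the O1–C8a bond of ring C. The handle is C8a of ring A: next to the C8 methoxy and opposite the C6 methoxy, it is, in a precursor lacking O1, the sole hydrogen-bearing carbon of an electron-rich tetraalkoxy ring A. An anodic dehydrogenative cyclisation of an open-chain 1,3-diketone should therefore close ring C and install the fifth oxygen of ring A in one operation. The precursor, diketone 9, links a 2,4-bis(benzyloxy)-3,5-dimethoxyphenyl ketone (ring A) to a 3,4,5-trimethoxybenzoyl unit (ring B) and arises from a syringate-derived benzoate by Claisen condensation; hydrogenolysis then frees the C5 and C7 hydroxyls.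

Key step: step 6

Assumptions on the chemistry:
- Methyl syringate (1) and 1-(3,4,5-trimethoxyphenyl)ethanone (8) are taken as commercial.
- The target has no stereocentre, so nothing has to be set or protected against scrambling.
- Diketone 9 is drawn as the keto form although it should exist mainly as the chelated enol.
- The ring A carbonyl carbon is carried from the start as a benzoate, so that no Lewis-acid acylation has to be run in the presence of a benzyl ether.

**Route**

Step 1
Reactants: 1 methyl 4-hydroxy-3,5-dimethoxybenzoate (methyl syringate); 2 benzyl bromide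
Product: 3 methyl 4-(benzyloxy)-3,5-dimethoxybenzoate
Conditions: K2CO3, DMF, 60 °C
Reagents that add atoms: benzyl bromide, BrCc1ccccc1
Why: Williamson ether synthesis; the phenoxide of 1, though flanked by two methoxy groups, should be alkylated readily by the reactive benzylic bromide, and the methyl ester is untouched by K2CO3.

Step 2
Reactants: 3 methyl 4-(benzyloxy)-3,5-dimethoxybenzoate
Product: 4 methyl 4-(benzyloxy)-2-bromo-3,5-dimethoxybenzoate
Conditions: NBS (1.05 equiv), MeCN, rt to 50 °C, dark
Reagents that add atoms: N-bromosuccinimide, O=C1CCC(=O)N1Br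
Why: Electrophilic aromatic bromination; the two equivalent free ring positions are each ortho to one methoxy and para to the other, so a single monobromide is expected, the first bromine slows a second substitution, and the unactivated benzyl ring and the ester should stay inert.

Step 3
Reactants: 4 methyl 4-(benzyloxy)-2-bromo-3,5-dimethoxybenzoate
Product: 6 4-(benzyloxy)-2-hydroxy-3,5-dimethoxybenzoic acid, via sodium bromobenzoate 5 (not isolated)
Conditions: NaOH (aq), THF, 60 °C, then THF and MeOH distilled off; CuSO4 (10 mol %), pyridine, H2O, 100 °C, N2; HCl (aq), 0 °C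
Reagents that add atoms: sodium hydroxide, [Na+].[OH-]
Why: Ester saponification followed by a copper-catalysed Ullmann-type hydroxylation, in which the ortho carboxylate binds copper and speeds exchange of bromide for hydroxide, the classical way from 2-bromobenzoic acids to salicylic acids; benzyl and methyl ethers are stable to hot aqueous base, and methanol is removed first so that no methoxide competes.

Step 4
Reactants: 6 4-(benzyloxy)-2-hydroxy-3,5-dimethoxybenzoic acid; 2 benzyl bromide (2.5 equiv)
Product: 7 benzyl 2,4-bis(benzyloxy)-3,5-dimethoxybenzoate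
Conditions: K2CO3 (3 equiv), DMF, 70 °C
Reagents that add atoms: benzyl bromide, BrCc1ccccc1
Why: Double Williamson-type alkylation; carboxylate and phenoxide are both benzylated by SN2 displacement, so the ester needed for the condensation and the protection of the future C5 oxygen are installed together.

Step 5
Reactants: 7 benzyl 2,4-bis(benzyloxy)-3,5-dimethoxybenzoate; 8 1-(3,4,5-trimethoxyphenyl)ethanone
Product: 9 1-[2,4-bis(benzyloxy)-3,5-dimethoxyphenyl]-3-(3,4,5-trimethoxyphenyl)propane-1,3-dione
Conditions: 8, LiN(SiMe3)2 (2.5 equiv), THF, −78 °C; then 7, −78 °C to rt (40 °C if needed); 1 M HCl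
Reagents that add atoms: none
Why: Crossed Claisen condensation of a preformed ketone enolate with a non-enolisable benzoate ester, pulled forward by deprotonation of the β-diketone product; benzyl and methyl ethers are inert to the amide base.

Step 6
Reactants: 9 1-[2,4-bis(benzyloxy)-3,5-dimethoxyphenyl]-3-(3,4,5-trimethoxyphenyl)propane-1,3-dione
Product: 10 5,7-bis(benzyloxy)-6,8-dimethoxy-2-(3,4,5-trimethoxyphenyl)-4H-chromen-4-one
Conditions: undivided cell, graphite anode, Pt cathode, anode potential held just past the first oxidation wave of 9 (expected near +1.2 V vs Ag/AgCl, to be fixed by cyclic voltammetry), n-Bu4NPF6 (0.1 M), (CF3)2CHOH/CH2Cl2 1:1, rt, about 2.1 F/mol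
Reagents that add atoms: none
Why: Proposed new method: at the carbon anode the tetraalkoxy ring A of 9 should give up one electron to form an arene radical cation, the oxygen of the chelated cis-enol on the ring B side then adds to the one hydrogen-bearing ring A carbon ortho to the ketone (the future C8a), and a second electron transfer with loss of the C8a proton rearomatises ring A while protons are reduced to hydrogen at the cathode. The closest known reaction types are the anodic dehydrogenative C–O cyclisations of biaryl-2-carboxylic acids to benzocoumarins and of anilides to benzoxazoles, together with the iron trichloride (FeCl3) mediated oxidative closure of an enol oxygen onto an alkoxy-substituted arene that gives benzofurans from α-aryl ketones. Ring C closes in a six-membered mode (6-endo counted on the C4a–C8a bond), with the enol oxygen, C2, C3 and C4 already held in one conjugated plane. No stereocentre is formed. Two selectivities are needed: oxidation of ring A in preference to ring B, which four alkoxy donors against three and the potential control should secure, and attack at the C–H carbon and not at the benzyloxy-bearing ortho carbon, which is favoured because C8a lies ortho and para to the methoxy groups at C8 and C6 and because only the C–H pathway ends in an irreversible proton loss. Hexafluoroisopropanol is chosen because it stabilises arene radical cations and is too weakly nucleophilic to intercept them.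

Step 7
Reactants: 10 5,7-bis(benzyloxy)-6,8-dimethoxy-2-(3,4,5-trimethoxyphenyl)-4H-chromen-4-one
Product: 11 5,7-dihydroxy-6,8-dimethoxy-2-(3,4,5-trimethoxyphenyl)-4H-chromen-4-one (5,7-dihydroxy-6,8,3',4',5'-pentamethoxyflavone)
Conditions: H2 (1 atm), 10% Pd/C, EtOAc/MeOH, rt
Reagents that add atoms: none
Why: Catalytic hydrogenolysis of two aryl benzyl ethers; the methyl ethers are inert and the conjugated C2–C3 double bond of the flavone is expected to survive at room temperature and atmospheric pressure if uptake is stopped after two equivalents.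

**Compound list**

1 | methyl 4-hydroxy-3,5-dimethoxybenzoate (methyl syringate) | COC(=O)c1cc(OC)c(O)c(OC)c1 | starting material
2 | benzyl bromide | BrCc1ccccc1 | starting material
3 | methyl 4-(benzyloxy)-3,5-dimethoxybenzoate | COC(=O)c1cc(OC)c(OCc2ccccc2)c(OC)c1 | intermediate
4 | methyl 4-(benzyloxy)-2-bromo-3,5-dimethoxybenzoate | COC(=O)c1cc(OC)c(OCc2ccccc2)c(OC)c1Br | intermediate
5 | sodium 4-(benzyloxy)-2-bromo-3,5-dimethoxybenzoate | [Na+].[O-]C(=O)c1cc(OC)c(OCc2ccccc2)c(OC)c1Br | intermediate
6 | 4-(benzyloxy)-2-hydroxy-3,5-dimethoxybenzoic acid | OC(=O)c1cc(OC)c(OCc2ccccc2)c(OC)c1O | intermediate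
7 | benzyl 2,4-bis(benzyloxy)-3,5-dimethoxybenzoate | COc1cc(C(=O)OCc2ccccc2)c(OCc2ccccc2)c(OC)c1OCc1ccccc1 | intermediate
8 | 1-(3,4,5-trimethoxyphenyl)ethanone | CC(=O)c1cc(OC)c(OC)c(OC)c1 | starting material
9 | 1-[2,4-bis(benzyloxy)-3,5-dimethoxyphenyl]-3-(3,4,5-trimethoxyphenyl)propane-1,3-dione | COc1cc(C(=O)CC(=O)c2cc(OC)c(OCc3ccccc3)c(OC)c2OCc2ccccc2)cc(OC)c1OC | intermediate
10 | 5,7-bis(benzyloxy)-6,8-dimethoxy-2-(3,4,5-trimethoxyphenyl)-4H-chromen-4-one | COc1cc(-c2cc(=O)c3c(OCc4ccccc4)c(OC)c(OCc4ccccc4)c(OC)c3o2)cc(OC)c1OC | intermediate
11 | 5,7-dihydroxy-6,8-dimethoxy-2-(3,4,5-trimethoxyphenyl)-4H-chromen-4-one | COc1cc(-c2cc(=O)c3c(O)c(OC)c(O)c(OC)c3o2)cc(OC)c1OC | target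

**Step count and risks**

Total steps: 7. Longest linear sequence: 7 steps (1 to 11); ketone 8 enters at step 5.

Steps most likely to fail:

1. Step 6 (anodic closure of the O1–C8a bond). Four processes could defeat it:
   - electron transfer from ring B, leading to closure onto the trimethoxyphenyl ring;
   - attack of the enol oxygen at the benzyloxy-bearing ortho carbon with loss of the benzyl group;
   - oxidative dealkylation of ring A towards a quinone;
   - further oxidation of the more highly oxygenated product.

   Fallback with known chemistry, setting out from 6: the acid is treated with MeLi (3.3 equiv, THF, 0 °C, inverse quench into cold aqueous HCl) to give the methyl ketone 1-[4-(benzyloxy)-2-hydroxy-3,5-dimethoxyphenyl]ethanone F1. Benzylation with 2 (K2CO3, DMF) gives 1-[2,4-bis(benzyloxy)-3,5-dimethoxyphenyl]ethanone F2. NBS in MeCN should brominate the single free ring position to give 1-[2,4-bis(benzyloxy)-6-bromo-3,5-dimethoxyphenyl]ethanone F3. Claisen condensation of its enolate (LiN(SiMe3)2, THF) with commercial methyl 3,4,5-trimethoxybenzoate (COC(=O)c1cc(OC)c(OC)c(OC)c1) gives 1-[2,4-bis(benzyloxy)-6-bromo-3,5-dimethoxyphenyl]-3-(3,4,5-trimethoxyphenyl)propane-1,3-dione F4. A copper-catalysed intramolecular Ullmann-type O-arylation of the enolate (CuBr 10 mol %, 1,10-phenanthroline, K3PO4, DMF, 110 °C) then forms the same O1–C8a bond from C–Br instead of C–H and rejoins the route at 10.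

2. Step 3 (copper-catalysed hydroxylation). The bromide is flanked on both sides, so reductive loss of bromine could outrun the exchange for hydroxide, and the electron-rich salicylic acid could lose CO2 if acidified warm. Fallback, setting out from 4: Miyaura borylation (bis(pinacolato)diboron, Pd(OAc)2, SPhos, KOAc, dioxane, 90 °C) gives methyl 4-(benzyloxy)-3,5-dimethoxy-2-(4,4,5,5-tetramethyl-1,3,2-dioxaborolan-2-yl)benzoate F5. Oxidation of the C–B bond with H2O2 in aqueous NaOH/THF, warming to saponify the methyl ester, and cold acidification bring the material back to the route at 6.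

3. Step 5 (Claisen condensation). Acyl transfer to the ester could be slow, because two alkoxy donors ortho and para to the carbonyl deactivate it and the ortho benzyloxy group hinders it; self-aldol condensation of the ketone could then take over. Fallback, setting out from 7: saponification (LiOH, THF/MeOH/H2O, 50 °C) gives 2,4-bis(benzyloxy)-3,5-dimethoxybenzoic acid F6. Oxalyl chloride with catalytic DMF in CH2Cl2 gives 2,4-bis(benzyloxy)-3,5-dimethoxybenzoyl chloride F7. C-acylation of ketone 8 under soft enolisation (MgBr2·OEt2, i-Pr2NEt, CH2Cl2, rt) then returns to the route at 9.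

**Further compounds**

F1 | step 6 | 1-[4-(benzyloxy)-2-hydroxy-3,5-dimethoxyphenyl]ethanone | CC(=O)c1cc(OC)c(OCc2ccccc2)c(OC)c1O
F2 | step 6 | 1-[2,4-bis(benzyloxy)-3,5-dimethoxyphenyl]ethanone | CC(=O)c1cc(OC)c(OCc2ccccc2)c(OC)c1OCc1ccccc1
F3 | step 6 | 1-[2,4-bis(benzyloxy)-6-bromo-3,5-dimethoxyphenyl]ethanone | CC(=O)c1c(Br)c(OC)c(OCc2ccccc2)c(OC)c1OCc1ccccc1
F4 | step 6 | 1-[2,4-bis(benzyloxy)-6-bromo-3,5-dimethoxyphenyl]-3-(3,4,5-trimethoxyphenyl)propane-1,3-dione | COc1cc(C(=O)CC(=O)c2c(Br)c(OC)c(OCc3ccccc3)c(OC)c2OCc2ccccc2)cc(OC)c1OC
F5 | step 3 | methyl 4-(benzyloxy)-3,5-dimethoxy-2-(4,4,5,5-tetramethyl-1,3,2-dioxaborolan-2-yl)benzoate | COC(=O)c1cc(OC)c(OCc2ccccc2)c(OC)c1B1OC(C)(C)C(C)(C)O1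
F6 | step 5 | 2,4-bis(benzyloxy)-3,5-dimethoxybenzoic acid | OC(=O)c1cc(OC)c(OCc2ccccc2)c(OC)c1OCc1ccccc1
F7 | step 5 | 2,4-bis(benzyloxy)-3,5-dimethoxybenzoyl chloride | ClC(=O)c1cc(OC)c(OCc2ccccc2)c(OC)c1OCc1ccccc1
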